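**Conventions.** Atom positions carry a letter: C1 = CH–OAc, C2 = ring CH2, C3 = quaternary carbon with CH3, C4 and C5 = cyclopentane CH2, C6 = C(OH)(isopropyl), C7 = ring-fusion CH, C8 = CH–O-aroyl, C9=C10 = alkene with CH3 on C10. β is the face of the C3 methyl group, α the opposite face. Compound numbers carry no letter.

**Compound key.** 1 3-methylcyclopent-2-en-1-one; 2 ethynyl(trimethyl)silane; 3 propanal; 4 alkenylalane; 5 aluminium enolate; 6 silylvinyl aldol; 7 vinyl aldol; 8 isopropylmagnesium chloride; 9 isopropylcerium dichloride; 10 diol; 11 alkylborane; 12 triol; 13 hydroxy keto aldehyde; 14 silyl-protected keto aldehyde; 15 trans-hydrindanone ketol; 16 its silyl ether; 17 silyl enol ether (precursor of the key step); 18 siloxycyclopropane; 19 β-chloro ketone; 20 hydroazulenone (product of the key step); 21 dihydroxy enone; 22 C1 acetate; 23 C8 alcohol; 24 4-hydroxybenzoic acid; 25 silyl ester; 26 silyloxy acid; 27 acid chloride; 28 silyl-protected target; 29 target.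

## Analysis of the target

Compound 29 is a trans-fused bicyclo[5.3.0]decene: a cyclopentane (C3–C4–C5–C6–C7) shares the C3–C7 bond with a cycloheptene (C1–C2–C3–C7–C8–C9=C10). It has five stereocentres: the quaternary C3 (methyl β), C7 (hydrogen α), the tertiary carbinol C6 (hydroxyl β, isopropyl α), C8 (aroyloxy α) and C1 (acetoxy α); in these position labels the configuration is 1S,3R,6R,7S,8S. C3, C7, C6 and C8 are contiguous, with the C6 hydroxyl cis to the angular methyl and on the face opposite the C8 oxygen, while C1 is remote and allylic. The tertiary alcohol is β to C8, so retro-aldol cleavage and dehydration threaten whenever C8 is a ketone. The two esters are different, both are allylic, and the phenol is free. The difficulty lies in the trans ring fusion next to a quaternary carbon (it is not enforced by thermodynamics), the crowded C3–C7–C6 triad, the seven-membered ring with a fixed alkene position, and the differentiation of three hydroxyl groups. The feature the plan rests on is the unit C8(O)–C9H=C10(CH3) between C7 and C1. With C8 as a ketone it is a β-methyl enone, and without C9 it is a 2-methylcyclohexanone (C8 carbonyl, C10 α-carbon) embedded in a trans-hydrindane. The seven-membered ring can therefore come from a six-membered one by inserting a single carbon between C8 and C10.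

## Retrosynthetic reasoning

**Ester bonds at C8 and C1.** The aryl ester of 29 is cut at the acyl–oxygen bond to alcohol 23 and silyl-protected acid 26 (through 28), and the acetate of 22 is cut back to diol 21. The acetate goes on first, while C1–OH is the only hydroxyl that can be acylated, and the aroyl group goes on last, once C8–OH exists. No stereocentre is touched.

**C8–H bond.** Alcohol 23 is traced to enone 22. The C8 carbinol is made by reduction because the tertiary C6 hydroxyl sits on the β-face and can deliver hydride to that face of the carbonyl, which gives the α-alcohol. A free reagent would attack from the α-face, away from the angular methyl.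

**C8–C9 and C9–C10 bonds (key disconnection).** Removing C9 from enone 20 leads, through β-chloro ketone 19 and siloxycyclopropane 18, to the six-membered silyl enol ether 17. Cutting here and not at a ring-closing bond of the cycloheptene means the medium ring never has to be cyclised. It is grown from a rigid trans-hydrindane on which C1, C3, C6 and C7 are already fixed. The forward reaction must add one carbon to the C8=C10 enol ether and break the bond between C8 and C10.

**Enol ether and silyl ethers.** Enol ether 17 comes from ketone 16, and 16 from ketol 15. The forward enolisation has to go toward C10 and must not expel the C1 oxygen.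

**C10–C1 bond.** Ketol 15 is opened by a retro-aldol cut to keto aldehyde 14. This bond is chosen because its formation creates the C1 carbinol together with the six-membered ring. The C1 hydroxyl is placed equatorial (α) by the axial angular methyl.

**Oxidation levels and the two-carbon arm.** Keto aldehyde 14 goes back through 13 to triol 12 and then to vinyl diol 10. The C8 ketone is kept as a carbinol until the C6 centre has been made, so that no 1,3-diketone ever forms.

**C6–isopropyl bond.** Diol 10 is cut to cyclopentanone 7 and the isopropylcerium reagent 9, made from 8. The side chain on C7 steers the nucleophile to the α-face, which puts the hydroxyl β.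

**C3–C2 and C7–C8 bonds.** Ketone 7 comes from the silylvinyl aldol 6. Aldol 6 is cut at C7–C8 (aldol with 3) and at C3–C2 (conjugate addition of alkenylalane 4, made from 2, to enone 1), with the aluminium enolate 5 linking the two events. The conjugate addition sets C3 under catalyst control. The bulky silylvinyl group then directs the aldehyde to the opposite face of C7. This fixes the trans relationship of the C7 side chain and the C3 arm, which later becomes the trans ring fusion.

## Alternatives that were turned down

**Alternative 1:** The C6–C7 bond is cut, so that the cyclopentane comes from the open-chain α-diazo ester A1 (C7 diazo carbon, C8 ester carbon, C6 a silyloxy methine). In the forward step Rh2(OAc)4 releases N2 from A1 and the rhodium carbenoid inserts into the C6–H bond to give the cyclopentane ester A2.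
- For: C6–H is the only C–H bond in a 1,5-relationship to the carbenoid carbon, it is tertiary and activated by oxygen, and the insertion is retentive. C3 is quaternary, so no 1,2-hydride shift competes. The C6 oxygen arrives already protected, with no organometallic addition to a hindered ketone. On the installation of the C6 carbinol this route is at least as strong as the chosen one.
- Against: the insertion has to join two carbons that each neighbour a fully substituted centre. The carbenoid can instead be trapped by the silyl ether oxygen as an oxonium ylide. The C7 configuration relative to C3 rests only on an epimerisable ester. A1 needs two remote stereocentres (C3 and C6, 1,4 in an open chain) made independently.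
- Comparison: after A2 the whole seven-membered ring is still missing, with C1 and C8 to be set on a flexible ring. The chosen route sets its stereocentres on five- and six-membered rings and obtains the seven-membered ring for one added carbon.

**Alternative 2:** The C3–C7 bond is cut and C3 is reconnected to C8, which leads to the decalin A3 (C8 a ring-fusion tertiary alcohol, C7 a mesylate). In the forward step KOtBu forms the C8 alkoxide, the ring bond C8–C3 anti-periplanar to the C7–O bond migrates to C7, ring A contracts to the cyclopentane and ring B grows to the cycloheptanone A4.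
- For: such decalins are available in enantiopure form by Robinson annulation chemistry. The shift is stereospecific (retention at C3, inversion at C7), so the trans fusion follows from the mechanism, and both rings of the target appear in one step. In skeletal economy and in certainty of the ring fusion this is stronger than the chosen route.
- Against: the secondary sulfonate lies between a ring-fusion carbinol and the fully substituted C6, so its formation is hard, and the alkoxide can close an epoxide onto C7 or cause elimination. The flexible cis-decalin can also present the C8–C9 bond for migration. More decisively, A4 has no oxygen at C1 and its alkene sits at C10=C1, out of conjugation. The target would need alkene migration, stereocontrolled oxidation at C1 on a seven-membered ring, and acidic removal of an acetal from a tertiary alcohol β to a ketone.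
- Comparison: the chosen route brings the C1 oxygen in through an aldol on the six-membered ring and places the alkene by elimination, so it reaches the full substitution pattern in fewer steps after the key event.

**Alternative 3:** The C5–C6 bond is cut, so the cyclopentanol is closed last from cycloheptene A5 (2-iodoethyl on C3, isopropyl ketone on C7). In the forward step SmI2 with HMPA reduces the primary iodide and the alkylsamarium adds to the ketone, giving A6.
- For: five-membered Barbier closures onto ketones are dependable and tolerate silyl ethers, acetals and an alkene. C1 and C8 already have their final oxidation level and configuration, so the endgame is shorter than the chosen one, which still needs a directed reduction at C8.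
- Against: every hard stereochemical problem (quaternary C3, the trans-related C7, C8, and the remote C1) is moved into A5, a mobile seven-membered ring without the cyclopentane that makes these centres controllable. C7 of A5 is α to the ketone and β to the C8 ether, so epimerisation and β-elimination threaten under the basic Barbier conditions. The facial selectivity at C6 depends on the acyl rotamer and on chelation, not on a ring.
- Comparison: the chosen route sets C6 by addition to a cyclopentanone anti to its neighbouring substituent and fixes the ring fusion before the seven-membered ring exists. The price is a longer endgame.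

Key step: step 10

**Remark on the starting enone:** the cyclopentenone must carry its methyl on the β-carbon (3-methylcyclopent-2-en-1-one, 1), because a 2-methyl isomer would need a carbonyl transposition to bring the ring oxygen to C6.

**Remark on open stereocentres:** 6, 7, 10, 11 and 12 are carried as mixtures of epimers at the carbinol carbon C8 and converge in step 5; 18 and 19 are open at the transient centres C8 and C10 and converge in the elimination. Their SMILES leave these centres unspecified.

## Route

Step 1
Reactants: 1 3-methylcyclopent-2-en-1-one; 2 ethynyl(trimethyl)silane; 3 propanal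
Product: 6 (2S,3S)-2-(1-hydroxypropyl)-3-methyl-3-[1-(trimethylsilyl)ethenyl]cyclopentan-1-one (C8 epimers), via alkenylalane 4 (not isolated), via aluminium enolate 5 (not isolated)
Conditions: 2, iBu2AlH, hexane/THF, 55 °C; then 1, Cu(OTf)2 (5 mol%), chiral sulfonate-bearing NHC ligand (5 mol%, transferred from its Ag2O-derived silver carbene), THF, −78 → −15 °C; then 3 (3 equiv), −78 → −40 °C; aq. potassium sodium tartrate
Reagents that add atoms: none
Why: Copper-catalysed enantioselective conjugate addition of an alkenylaluminium to a β-substituted cyclopentenone sets the quaternary centre C3 under catalyst control (the ligand enantiomer is chosen to give 3S in 6), and the regiodefined aluminium enolate 5 is trapped in a tandem aldol addition with 3, forming C7–C8. The aldehyde approaches C7 anti to the bulky 1-silylvinyl group on the neighbouring C3, so the side chain ends cis to the methyl group (C7–H α); the carbinol centre C8 (mainly the anti aldol through a Zimmerman–Traxler chair) need not be controlled because it is oxidised in step 5.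

Step 2
Reactants: 6 (2S,3S)-2-(1-hydroxypropyl)-3-methyl-3-[1-(trimethylsilyl)ethenyl]cyclopentan-1-one
Product: 7 (2S,3R)-3-ethenyl-2-(1-hydroxypropyl)-3-methylcyclopentan-1-one (C8 epimers)
Conditions: CF3CO2H (5 equiv), CH2Cl2, 0 → 22 °C; then NaHCO3, MeOH
Reagents that add atoms: none
Why: Protodesilylation of the vinylsilane: ipso protonation gives a β-silyl-stabilised cation that loses the silyl group to trifluoroacetate and leaves the plain vinyl group. The secondary β-hydroxy ketone should survive the short anhydrous acid treatment; any trifluoroacetate formed is cleaved in the bicarbonate/methanol work-up.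

Step 3
Reactants: 7 (2S,3R)-3-ethenyl-2-(1-hydroxypropyl)-3-methylcyclopentan-1-one; 8 isopropylmagnesium chloride
Product: 10 (1R,2S,3R)-3-ethenyl-2-(1-hydroxypropyl)-3-methyl-1-(propan-2-yl)cyclopentan-1-ol (C8 epimers), via isopropylcerium dichloride 9 (not isolated)
Conditions: 8 (4 equiv), CeCl3 (4 equiv, dried), THF, −78 °C, 1 h; then 7, −78 → −40 °C; aq. NH4Cl
Reagents that add atoms: none
Why: Organocerium 1,2-addition: the weakly basic, strongly nucleophilic reagent 9 (one equivalent is spent on the hydroxyl) adds to the hindered, enolisable ketone without enolisation, β-hydride reduction or retro-aldol at −78 °C. Attack comes from the α-face, anti to the C7 side chain, which places the isopropyl group α and the new tertiary hydroxyl β (6R), cis to the angular methyl.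

Step 4
Reactants: 10 (1R,2S,3R)-3-ethenyl-2-(1-hydroxypropyl)-3-methyl-1-(propan-2-yl)cyclopentan-1-ol
Product: 12 (1R,2S,3R)-3-(2-hydroxyethyl)-2-(1-hydroxypropyl)-3-methyl-1-(propan-2-yl)cyclopentan-1-ol (C8 epimers), via alkylborane 11 (not isolated)
Conditions: 9-BBN (3.5 equiv), THF, 0 → 50 °C; then NaOH, H2O2, 0 °C → rt
Reagents that add atoms: hydrogen peroxide, OO
Why: Anti-Markovnikov hydroboration–oxidation of the monosubstituted alkene: 9-BBN places boron on the terminal carbon of the neopentyl-type vinyl group and alkaline peroxide replaces it by hydroxyl, with no stereocentre involved. The excess borane covers the two free hydroxyl groups.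

Step 5
Reactants: 12 (1R,2S,3R)-3-(2-hydroxyethyl)-2-(1-hydroxypropyl)-3-methyl-1-(propan-2-yl)cyclopentan-1-ol
Product: 13 2-[(1R,2R,3R)-3-hydroxy-1-methyl-2-propanoyl-3-(propan-2-yl)cyclopentyl]acetaldehyde
Conditions: (COCl)2, DMSO, CH2Cl2, −78 °C; Et3N, −78 → −20 °C
Reagents that add atoms: none
Why: Swern oxidation: the primary and the hindered secondary alcohol are both activated at −78 °C before the base is added, so the aldehyde never meets a free C8 hydroxyl (no lactol, no lactone), and the tertiary alcohol cannot be oxidised. The two C8 epimers converge here.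

Step 6
Reactants: 13 2-[(1R,2R,3R)-3-hydroxy-1-methyl-2-propanoyl-3-(propan-2-yl)cyclopentyl]acetaldehyde
Product: 14 2-[(1R,2R,3R)-1-methyl-2-propanoyl-3-(propan-2-yl)-3-(triethylsilyloxy)cyclopentyl]acetaldehyde
Conditions: Et3SiOTf, 2,6-lutidine, CH2Cl2, −78 °C
Reagents that add atoms: triethylsilyl trifluoromethanesulfonate, CC[Si](CC)(CC)OS(=O)(=O)C(F)(F)F
Why: Silylation of the tertiary alcohol with a silyl triflate and a hindered pyridine base at −78 °C is fast enough to leave aldehyde and ketone untouched. The silyl ether blocks retro-aldol cleavage of the C6–C7 bond in the basic step that follows.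

Step 7
Reactants: 14 2-[(1R,2R,3R)-1-methyl-2-propanoyl-3-(propan-2-yl)-3-(triethylsilyloxy)cyclopentyl]acetaldehyde
Product: 15 (3R,3aR,5R,6S,7aR)-6-hydroxy-5,7a-dimethyl-3-(propan-2-yl)-3-(triethylsilyloxy)octahydro-4H-inden-4-one
Conditions: K2CO3 (0.5 equiv), MeOH, 0 °C → rt, 0.01 M
Reagents that add atoms: none
Why: Intramolecular aldol addition (6-enolendo-exo-trig) of the C10 enolate of the ethyl ketone to the aldehyde closes the cyclohexanone; C7–H lies between two fully substituted carbons and is not removed, so the trans relationship set in step 1 becomes the trans ring fusion. The new C1 hydroxyl takes the equatorial α-position, away from the axial angular methyl, and this isomer is also the thermodynamic one under reversible conditions. The C10 methyl settles equatorial and ceases to be a stereocentre in step 9.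

Step 8
Reactants: 15 (3R,3aR,5R,6S,7aR)-6-hydroxy-5,7a-dimethyl-3-(propan-2-yl)-3-(triethylsilyloxy)octahydro-4H-inden-4-one
Product: 16 (3R,3aR,5R,6S,7aR)-6-(tert-butyldimethylsilyloxy)-5,7a-dimethyl-3-(propan-2-yl)-3-(triethylsilyloxy)octahydro-4H-inden-4-one
Conditions: tBuMe2SiOTf, 2,6-lutidine, CH2Cl2, −78 → 0 °C
Reagents that add atoms: tert-butyldimethylsilyl trifluoromethanesulfonate, CC(C)(C)[Si](C)(C)OS(=O)(=O)C(F)(F)F
Why: Silyl triflate protection of the secondary β-hydroxy ketone at low temperature with a non-nucleophilic base avoids retro-aldol cleavage and elimination.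

Step 9
Reactants: 16 (3R,3aR,5R,6S,7aR)-6-(tert-butyldimethylsilyloxy)-5,7a-dimethyl-3-(propan-2-yl)-3-(triethylsilyloxy)octahydro-4H-inden-4-one
Product: 17 (3R,3aR,6S,7aR)-6-(tert-butyldimethylsilyloxy)-5,7a-dimethyl-3-(propan-2-yl)-3-(triethylsilyloxy)-4-(trimethylsilyloxy)-2,3,3a,6,7,7a-hexahydro-1H-indene
Conditions: Me3SiOTf, Et3N, CH2Cl2, −20 → 0 °C; cold aq. NaHCO3
Reagents that add atoms: trimethylsilyl trifluoromethanesulfonate, C[Si](C)(C)OS(=O)(=O)C(F)(F)F
Why: Soft enolisation: O-silylation of the ketone followed by deprotonation with Et3N gives the silyl enol ether without a free enolate, so the β-silyloxy group at C1 is not expelled. The axial C10–H is accessible, whereas C7–H is buried between C3 and C6 and an enol ether toward C7 would suffer severe allylic strain with both, so the C8=C10 isomer forms.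

Step 10
Reactants: 17 (3R,3aR,6S,7aR)-6-(tert-butyldimethylsilyloxy)-5,7a-dimethyl-3-(propan-2-yl)-3-(triethylsilyloxy)-4-(trimethylsilyloxy)-2,3,3a,6,7,7a-hexahydro-1H-indene
Product: 20 (3R,3aR,7S,8aR)-7-(tert-butyldimethylsilyloxy)-6,8a-dimethyl-3-(propan-2-yl)-3-(triethylsilyloxy)-2,3,3a,7,8,8a-hexahydroazulen-4(1H)-one, via siloxycyclopropane 18 (not isolated), via β-chloro ketone 19 (not isolated)
Conditions: Et2Zn, CH2I2, CH2Cl2, 0 °C → rt; pyridine, filter, concentrate; then FeCl3 (2.5 equiv), pyridine, DMF, 0 °C → rt; then NaOAc, MeOH, 60 °C
Reagents that add atoms: diiodomethane, ICI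
Why: The electron-rich, tetrasubstituted silyl enol ether 17 takes up methylene from the Furukawa zinc carbenoid (EtZnCH2I) in a concerted [2+1] butterfly-type transfer that closes the three-membered ring C8–C9–C10 of siloxycyclopropane 18; either face may react because both new centres are erased afterwards. FeCl3 then oxidises 18 by single-electron transfer, the silyl group leaves as Me3SiCl, and the cyclopropyloxy radical undergoes β-scission of the internal C8–C10 bond, so that C8 becomes the carbonyl and C10 a tertiary radical that takes chlorine from a second FeCl3 to give β-chloro ketone 19. The seven-membered ring is thus formed by enlargement of the six-membered ring, with C9 ending between C8 and C10, and not by an end-to-end closure. NaOAc removes HCl through the C9 enolate (E1cB) and places the alkene at C9=C10 in conjugation with the C8 carbonyl. This is the Ito–Saegusa FeCl3 ring expansion of siloxycyclopropanes; its closest model is the conversion of the more substituted silyl enol ether of 2-methylcyclohexanone into 3-methylcyclohept-2-enone. No stereocentre is made or touched, so C1, C3, C6 and C7 are carried over from the rigid hydrindane. The step needs the C8=C10 regiochemistry of the enol ether (fixed in step 9), cleavage of the internal and not the external cyclopropane bond (secured by the tertiary radical and the strain released), and elimination toward C9 (the only direction that gives a conjugated enone).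

Step 11
Reactants: 20 (3R,3aR,7S,8aR)-7-(tert-butyldimethylsilyloxy)-6,8a-dimethyl-3-(propan-2-yl)-3-(triethylsilyloxy)-2,3,3a,7,8,8a-hexahydroazulen-4(1H)-one
Product: 21 (3R,3aR,7S,8aR)-3,7-dihydroxy-6,8a-dimethyl-3-(propan-2-yl)-2,3,3a,7,8,8a-hexahydroazulen-4(1H)-one
Conditions: HF·pyridine, pyridine, THF, 0 °C → rt
Reagents that add atoms: none
Why: Fluoride cleavage of both silyl ethers under buffered, weakly acidic conditions spares the β-hydroxy enone from the retro-aldol cleavage that a basic fluoride source could cause.

Step 12
Reactants: 21 (3R,3aR,7S,8aR)-3,7-dihydroxy-6,8a-dimethyl-3-(propan-2-yl)-2,3,3a,7,8,8a-hexahydroazulen-4(1H)-one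
Product: 22 (3R,3aR,7S,8aR)-7-acetoxy-3-hydroxy-6,8a-dimethyl-3-(propan-2-yl)-2,3,3a,7,8,8a-hexahydroazulen-4(1H)-one
Conditions: Ac2O, pyridine, DMAP (cat.), CH2Cl2, 0 °C
Reagents that add atoms: acetic anhydride, CC(=O)OC(C)=O
Why: Chemoselective acylation: the secondary allylic hydroxyl at C1 is acetylated under nucleophilic catalysis at 0 °C, while the tertiary C6 hydroxyl does not react.

Step 13
Reactants: 22 (3R,3aR,7S,8aR)-7-acetoxy-3-hydroxy-6,8a-dimethyl-3-(propan-2-yl)-2,3,3a,7,8,8a-hexahydroazulen-4(1H)-one
Product: 23 (3R,3aS,4S,7S,8aR)-7-acetoxy-6,8a-dimethyl-3-(propan-2-yl)-1,2,3,3a,4,7,8,8a-octahydroazulene-3,4-diol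
Conditions: Me4NBH(OAc)3, AcOH/MeCN (1:1), −30 → −10 °C
Reagents that add atoms: none
Why: Evans–Saksena reduction: the tertiary C6 hydroxyl exchanges onto boron and the alkoxy(diacetoxy)borohydride delivers hydride through a six-membered transition state to the β-face of the C8 carbonyl, giving the α-alcohol (8S), anti to the C6 hydroxyl. An external hydride would instead attack from the α-face, away from the angular methyl; the reagent reduces the enone in the 1,2-sense and leaves the acetate alone.

Step 14
Reactants: 24 4-hydroxybenzoic acid
Product: 26 4-(tert-butyldimethylsilyloxy)benzoic acid, via silyl ester 25 (not isolated)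
Conditions: tBuMe2SiCl (2.4 equiv), imidazole, DMF, rt; then AcOH/THF/H2O, rt
Reagents that add atoms: tert-butyl(chloro)dimethylsilane, CC(C)(C)[Si](C)(C)Cl
Why: Silylation of phenol and acid, followed by selective hydrolysis of the labile silyl ester under mild aqueous acid, gives the O-silyl acid.

Step 15
Reactants: 23 (3R,3aS,4S,7S,8aR)-7-acetoxy-6,8a-dimethyl-3-(propan-2-yl)-1,2,3,3a,4,7,8,8a-octahydroazulene-3,4-diol; 26 4-(tert-butyldimethylsilyloxy)benzoic acid
Product: 28 (3R,3aS,4S,7S,8aR)-7-acetoxy-3-hydroxy-6,8a-dimethyl-3-(propan-2-yl)-1,2,3,3a,4,7,8,8a-octahydroazulen-4-yl 4-(tert-butyldimethylsilyloxy)benzoate, via acid chloride 27 (not isolated)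
Conditions: 26, (COCl)2, DMF (cat.), CH2Cl2, 0 °C → rt, concentrate; then 23, Et3N, DMAP, CH2Cl2, 0 → 35 °C
Reagents that add atoms: none
Why: Acid chloride formation with oxalyl chloride under DMF catalysis, then DMAP-catalysed acylation of the secondary allylic alcohol. The tertiary hydroxyl is inert, and C8 keeps its configuration because only the acyl–oxygen bond is formed.

Step 16
Reactants: 28 (3R,3aS,4S,7S,8aR)-7-acetoxy-3-hydroxy-6,8a-dimethyl-3-(propan-2-yl)-1,2,3,3a,4,7,8,8a-octahydroazulen-4-yl 4-(tert-butyldimethylsilyloxy)benzoate
Product: 29 (3R,3aS,4S,7S,8aR)-7-acetoxy-3-hydroxy-6,8a-dimethyl-3-(propan-2-yl)-1,2,3,3a,4,7,8,8a-octahydroazulen-4-yl 4-hydroxybenzoate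
Conditions: KHF2, MeOH, rt
Reagents that add atoms: none
Why: Aryl silyl ethers are cleaved by bifluoride in methanol at room temperature much faster than esters are attacked, so the phenol is released without ester cleavage or acyl migration.

## Compound list

1 | 3-methylcyclopent-2-en-1-one | CC1=CC(=O)CC1 | starting material
2 | ethynyl(trimethyl)silane | C#C[Si](C)(C)C | starting material
3 | propanal | CCC=O | starting material
4 | bis(2-methylpropyl)[1-(trimethylsilyl)ethenyl]aluminium | C=C([Si](C)(C)C)[Al](CC(C)C)CC(C)C | intermediate (not isolated)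
5 | diisobutylaluminium enolate of (3S)-3-methyl-3-[1-(trimethylsilyl)ethenyl]cyclopentanone (C6–O–Al, C6=C7) | C=C([Si](C)(C)C)[C@@]1(C)CCC(O[Al](CC(C)C)CC(C)C)=C1 | intermediate (not isolated)
6 | (2S,3S)-2-(1-hydroxypropyl)-3-methyl-3-[1-(trimethylsilyl)ethenyl]cyclopentan-1-one (C8 epimers; C7 side chain cis to methyl) | C=C([Si](C)(C)C)[C@@]1(C)CCC(=O)[C@@H]1C(O)CC | intermediate
7 | (2S,3R)-3-ethenyl-2-(1-hydroxypropyl)-3-methylcyclopentan-1-one (C8 epimers) | C=C[C@@]1(C)CCC(=O)[C@@H]1C(O)CC | intermediate
8 | isopropylmagnesium chloride | CC(C)[Mg]Cl | starting material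
9 | isopropylcerium dichloride | CC(C)[Ce](Cl)Cl | intermediate (not isolated)
10 | (1R,2S,3R)-3-ethenyl-2-(1-hydroxypropyl)-3-methyl-1-(propan-2-yl)cyclopentan-1-ol (C8 epimers; C6–OH β) | C=C[C@@]1(C)CC[C@@](O)(C(C)C)[C@@H]1C(O)CC | intermediate
11 | B-alkyl-9-borabicyclo[3.3.1]nonane from 10 (boron on C1) | B1(CC[C@@]2(C)CC[C@@](O)(C(C)C)[C@@H]2C(O)CC)C2CCCC1CCC2 | intermediate (not isolated)
12 | (1R,2S,3R)-3-(2-hydroxyethyl)-2-(1-hydroxypropyl)-3-methyl-1-(propan-2-yl)cyclopentan-1-ol (C8 epimers) | OCC[C@@]1(C)CC[C@@](O)(C(C)C)[C@@H]1C(O)CC | intermediate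
13 | 2-[(1R,2R,3R)-3-hydroxy-1-methyl-2-propanoyl-3-(propan-2-yl)cyclopentyl]acetaldehyde | O=CC[C@@]1(C)CC[C@@](O)(C(C)C)[C@@H]1C(=O)CC | intermediate
14 | 2-[(1R,2R,3R)-1-methyl-2-propanoyl-3-(propan-2-yl)-3-(triethylsilyloxy)cyclopentyl]acetaldehyde | O=CC[C@@]1(C)CC[C@@](O[Si](CC)(CC)CC)(C(C)C)[C@@H]1C(=O)CC | intermediate
15 | (3R,3aR,5R,6S,7aR)-6-hydroxy-5,7a-dimethyl-3-(propan-2-yl)-3-(triethylsilyloxy)octahydro-4H-inden-4-one (trans-fused; C1–OH α, C10–CH3 β) | O[C@H]1C[C@@]2(C)CC[C@@](O[Si](CC)(CC)CC)(C(C)C)[C@@H]2C(=O)[C@@H]1C | intermediate
16 | (3R,3aR,5R,6S,7aR)-6-(tert-butyldimethylsilyloxy)-5,7a-dimethyl-3-(propan-2-yl)-3-(triethylsilyloxy)octahydro-4H-inden-4-one | CC(C)(C)[Si](C)(C)O[C@H]1C[C@@]2(C)CC[C@@](O[Si](CC)(CC)CC)(C(C)C)[C@@H]2C(=O)[C@@H]1C | intermediate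
17 | (3R,3aR,6S,7aR)-6-(tert-butyldimethylsilyloxy)-5,7a-dimethyl-3-(propan-2-yl)-3-(triethylsilyloxy)-4-(trimethylsilyloxy)-2,3,3a,6,7,7a-hexahydro-1H-indene (C8=C10 silyl enol ether) | CC(C)(C)[Si](C)(C)O[C@H]1C[C@@]2(C)CC[C@@](O[Si](CC)(CC)CC)(C(C)C)[C@@H]2C(O[Si](C)(C)C)=C1C | intermediate
18 | siloxycyclopropane: 17 with CH2 (C9) bridging C8 and C10 (both cyclopropane faces possible) | CC(C)(C)[Si](C)(C)O[C@H]1C[C@@]2(C)CC[C@@](O[Si](CC)(CC)CC)(C(C)C)[C@@H]2C3(O[Si](C)(C)C)CC13C | intermediate (not isolated)
19 | β-chloro ketone: ring-enlarged C8 ketone with C9H2 and C10(Cl)(CH3) (C10 epimers) | CC(C)(C)[Si](C)(C)O[C@H]1C[C@@]2(C)CC[C@@](O[Si](CC)(CC)CC)(C(C)C)[C@@H]2C(=O)CC1(C)Cl | intermediate (not isolated)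
20 | (3R,3aR,7S,8aR)-7-(tert-butyldimethylsilyloxy)-6,8a-dimethyl-3-(propan-2-yl)-3-(triethylsilyloxy)-2,3,3a,7,8,8a-hexahydroazulen-4(1H)-one | CC(C)(C)[Si](C)(C)O[C@H]1C[C@@]2(C)CC[C@@](O[Si](CC)(CC)CC)(C(C)C)[C@@H]2C(=O)C=C1C | intermediate
21 | (3R,3aR,7S,8aR)-3,7-dihydroxy-6,8a-dimethyl-3-(propan-2-yl)-2,3,3a,7,8,8a-hexahydroazulen-4(1H)-one | O[C@H]1C[C@@]2(C)CC[C@@](O)(C(C)C)[C@@H]2C(=O)C=C1C | intermediate
22 | (3R,3aR,7S,8aR)-7-acetoxy-3-hydroxy-6,8a-dimethyl-3-(propan-2-yl)-2,3,3a,7,8,8a-hexahydroazulen-4(1H)-one | CC(=O)O[C@H]1C[C@@]2(C)CC[C@@](O)(C(C)C)[C@@H]2C(=O)C=C1C | intermediate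
23 | (3R,3aS,4S,7S,8aR)-7-acetoxy-6,8a-dimethyl-3-(propan-2-yl)-1,2,3,3a,4,7,8,8a-octahydroazulene-3,4-diol (C8–OH α) | CC(=O)O[C@H]1C[C@@]2(C)CC[C@@](O)(C(C)C)[C@@H]2[C@@H](O)C=C1C | intermediate
24 | 4-hydroxybenzoic acid | OC(=O)c1ccc(O)cc1 | starting material
25 | tert-butyldimethylsilyl 4-(tert-butyldimethylsilyloxy)benzoate | CC(C)(C)[Si](C)(C)OC(=O)c1ccc(O[Si](C)(C)C(C)(C)C)cc1 | intermediate (not isolated)
26 | 4-(tert-butyldimethylsilyloxy)benzoic acid | OC(=O)c1ccc(O[Si](C)(C)C(C)(C)C)cc1 | intermediate
27 | 4-(tert-butyldimethylsilyloxy)benzoyl chloride | ClC(=O)c1ccc(O[Si](C)(C)C(C)(C)C)cc1 | intermediate (not isolated)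
28 | (3R,3aS,4S,7S,8aR)-7-acetoxy-3-hydroxy-6,8a-dimethyl-3-(propan-2-yl)-1,2,3,3a,4,7,8,8a-octahydroazulen-4-yl 4-(tert-butyldimethylsilyloxy)benzoate | CC(=O)O[C@H]1C[C@@]2(C)CC[C@@](O)(C(C)C)[C@@H]2[C@@H](OC(=O)c2ccc(O[Si](C)(C)C(C)(C)C)cc2)C=C1C | intermediate
29 | (3R,3aS,4S,7S,8aR)-7-acetoxy-3-hydroxy-6,8a-dimethyl-3-(propan-2-yl)-1,2,3,3a,4,7,8,8a-octahydroazulen-4-yl 4-hydroxybenzoate | CC(=O)O[C@H]1C[C@@]2(C)CC[C@@](O)(C(C)C)[C@@H]2[C@@H](OC(=O)c2ccc(O)cc2)C=C1C | target

## Step count and least certain steps

Total step count: 16 (step 14 prepares acid 26 from 24). Longest linear sequence: 15 steps (1 to 29 through steps 1–13, 15 and 16).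

**Step 10 (key step).** The most likely failure is slow methylene transfer to the crowded, tetrasubstituted enol ether, so that unreacted 17 hydrolyses back to 16 on work-up. A second risk is loss of the C6 silyl ether to FeCl3, followed by retro-aldol opening of the five-membered ring during the basic elimination. The fallback sets out from 17 and uses a dihalocarbene in place of the zinc carbenoid. CHBr3 and KOtBu in pentane at −20 °C should give the dibromo(siloxy)cyclopropane F1. Warming opens it electrocyclically with loss of Me3SiBr to the ring-enlarged 2-bromo enone F2, which has bromine on C9 and the same C8 ketone and C9=C10 alkene. Hydrodebromination with Bu3SnH and Pd(PPh3)4 returns to 20.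

**Step 1.** The aluminium enolate 5 may add sluggishly to propanal next to the new quaternary centre, excess alane may consume the aldehyde by 1,2-addition, and face selectivity at C7 may erode if the mixture has to be warmed. The fallback sets out from 1 and separates the two events. After the conjugate addition, enolate 5 is quenched with Me3SiOTf and the trimethylsilyl enol ether F3 is isolated. A Mukaiyama aldol of F3 with 3 and BF3·OEt2 at −78 °C then forms C7–C8 through an open transition state, again anti to the silylvinyl group, and returns to 6.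

**Step 2.** Acid may dehydrate the β-hydroxy ketone, or the vinylsilane may be protonated at its terminal carbon and trigger a cationic skeletal shift at the neighbouring quaternary centre. The fallback sets out from 6 and keeps silicon until the arm is an aldehyde. Reagent 9 is added to 6 under the conditions of step 3 to give the silylvinyl diol F4. Hydroboration–oxidation of the vinylsilane (BH3·THF, then NaOH/H2O2) gives the β-hydroxysilane triol F5, and Swern oxidation gives the α-silyl keto aldehyde F6. F6 loses its silyl group on brief treatment with KF in wet MeOH at 0 °C, as α-silyl carbonyl compounds do, and the route is rejoined at 13.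

**Step 7.** The ketol may dehydrate to the conjugated enone under the basic conditions, or the hydroxyl may be formed with incomplete control at C1. The fallback sets out from 14 and takes the dehydration on purpose. KOH in MeOH at 50 °C gives the cyclohexenone F7 (C10=C1). Nucleophilic epoxidation with H2O2 and NaOH attacks C1 from the α-face, away from the axial angular methyl, to give the epoxy ketone F8. Reductive cleavage of the Cα–O bond with SmI2 in THF/MeOH at −78 °C returns to 15 with the C1 hydroxyl α.

**Step 13.** The hindered tertiary hydroxyl may exchange onto boron too slowly, so that undirected reduction from the α-face competes and lowers the face selectivity at C8. The fallback sets out from 22 and uses the undirected preference. Luche reduction (NaBH4, CeCl3·7H2O, MeOH, −78 °C) should give the C8 β-alcohol F9. A Mitsunobu esterification of F9 with acid 26 (PPh3, DIAD, toluene) inverts C8 and returns to the route at 28, bypassing 23.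

## Further compounds

F1 | step 10 | dibromo(siloxy)cyclopropane: 17 with CBr2 bridging C8 and C10 | CC(C)(C)[Si](C)(C)O[C@H]1C[C@@]2(C)CC[C@@](O[Si](CC)(CC)CC)(C(C)C)[C@@H]2C3(O[Si](C)(C)C)C(Br)(Br)C13C
F2 | step 10 | 2-bromo enone: 20 with bromine on C9 | CC(C)(C)[Si](C)(C)O[C@H]1C[C@@]2(C)CC[C@@](O[Si](CC)(CC)CC)(C(C)C)[C@@H]2C(=O)C(Br)=C1C
F3 | step 1 | trimethylsilyl enol ether of (3S)-3-methyl-3-[1-(trimethylsilyl)ethenyl]cyclopentanone (C6=C7) | C=C([Si](C)(C)C)[C@@]1(C)CCC(O[Si](C)(C)C)=C1
F4 | step 2 | silylvinyl diol: 10 with the 1-(trimethylsilyl)ethenyl group on C3 (C8 epimers) | C=C([Si](C)(C)C)[C@@]1(C)CC[C@@](O)(C(C)C)[C@@H]1C(O)CC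
F5 | step 2 | β-hydroxysilane triol: 12 with trimethylsilyl on C2 (C2 and C8 epimers) | OCC([Si](C)(C)C)[C@@]1(C)CC[C@@](O)(C(C)C)[C@@H]1C(O)CC
F6 | step 2 | α-silyl keto aldehyde: 13 with trimethylsilyl on C2 (C2 epimers) | O=CC([Si](C)(C)C)[C@@]1(C)CC[C@@](O)(C(C)C)[C@@H]1C(=O)CC
F7 | step 7 | trans-hydrindenone: C8 ketone with C10=C1 alkene and C6 triethylsilyl ether | CC1=CC[C@@]2(C)CC[C@@](O[Si](CC)(CC)CC)(C(C)C)[C@@H]2C1=O
F8 | step 7 | α-epoxy ketone: F7 with an α-epoxide across C10–C1 | C[C@]12O[C@H]1C[C@@]3(C)CC[C@@](O[Si](CC)(CC)CC)(C(C)C)[C@@H]3C2=O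
F9 | step 13 | C8 epimer of 23 (C8–OH β) | CC(=O)O[C@H]1C[C@@]2(C)CC[C@@](O)(C(C)C)[C@@H]2[C@H](O)C=C1C
A1 | alternative 1 | open-chain α-diazo ester: methyl 2-diazo-3-methyl-6-(tert-butyldimethylsilyloxy)-7-methyl-3-[2-(triisopropylsilyloxy)ethyl]octanoate with C3 and C6 as in the target | COC(=O)C(=[N+]=[N-])[C@@](C)(CCO[Si](C(C)C)(C(C)C)C(C)C)CC[C@@H](O[Si](C)(C)C(C)(C)C)C(C)C
A2 | alternative 1 | cyclopentane ester from C–H insertion with C3, C6 and C7 set | COC(=O)[C@H]1[C@](O[Si](C)(C)C(C)(C)C)(C(C)C)CC[C@]1(C)CCO[Si](C(C)C)(C(C)C)C(C)C
A3 | alternative 2 | cis-decalin with C8 ring-fusion tertiary alcohol, C7 mesylate and C6 methoxymethyl ether | CC1=CC[C@@]2(C)CC[C@@](OCOC)(C(C)C)[C@H](OS(C)(=O)=O)[C@@]2(O)C1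
A4 | alternative 2 | trans-fused hydroazulen-8-one with C6 methoxymethyl ether and C10=C1 alkene | CC1=CC[C@@]2(C)CC[C@@](OCOC)(C(C)C)[C@@H]2C(=O)C1
A5 | alternative 3 | cycloheptene with 2-iodoethyl on C3, isopropyl ketone on C7, C8 methoxymethyl ether and C1 silyl ether | CC(C)(C)[Si](C)(C)O[C@H]1C[C@@](C)(CCI)[C@H](C(=O)C(C)C)[C@@H](OCOC)C=C1C
A6 | alternative 3 | trans-hydroazulene with the C6 tertiary alcohol from Barbier closure | CC(C)(C)[Si](C)(C)O[C@H]1C[C@@]2(C)CC[C@@](O)(C(C)C)[C@@H]2[C@@H](OCOC)C=C1C
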